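**Plan**

1. Feature: the ring is numbered C1 (carries the acrylate arm C7=C8–C9), C2 (=CH), C3 (CO2H), C4 (catechol), C5 and C6 (CO2H). The cis C5/C6 diacid is a maleate, the trans C3-carboxyl/C4-aryl pair is a caffeate, and C2=C1–C7 is a propargyl unit whose C7 oxygen can be esterified by the C6 carboxyl, giving a 1,6-enyne plus one alkene.
2. Cuts: first C7=C8 and the danshensu ester (olefination), then C1–C6, C4–C5 and C2–C3 of the cyclohexene in one operation, then the two ester bonds of the maleate.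
3. Forward: tert-butyl propargyl maleate and a 4-methoxybenzyl-protected tert-butyl caffeate are each made in two steps. One rhodium-catalysed [2+2+2] step closes the γ-lactone (C6 carboxyl to C7) and then the cyclohexene.
4. The lactone is opened and the acid trapped as a 4-methoxybenzyl ester, C7 is oxidised to the aldehyde, the danshensu arm is added by Horner–Wadsworth–Emmons olefination, and CF3CO2H removes every protecting group in one step.
5. Stereochemistry: C5/C6 cis from the Z-maleate, C3/C4 trans from the E-caffeate, C4/C5 trans from insertion of the caffeate anti to the C5 ester, absolute configuration from the chiral bisphosphine, and the side-chain centre from (R)-danshensu.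

Key step: step 5

Assumption: (R)-BINAP is taken to favour the enyne face that leads to the (5R,6S,7R,7aR) lactone; if the sense of induction proves opposite, (S)-BINAP is used and nothing else changes.

**Route**

Step 1
Reactants: 1 maleic anhydride; 2 propargyl alcohol (prop-2-yn-1-ol)
Product: 3 (Z)-4-oxo-4-(prop-2-yn-1-yloxy)but-2-enoic acid (monopropargyl maleate)
Conditions: toluene, 80 °C, no catalyst
Reagents that add atoms: none
Why: Uncatalysed alcoholysis of a cyclic anhydride (ring-opening esterification) should stop at the half ester, and the absence of base or nucleophilic catalyst keeps the alkene Z.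

Step 2
Reactants: 3 monopropargyl maleate
Product: 4 tert-butyl prop-2-yn-1-yl (Z)-but-2-enedioate (tert-butyl propargyl maleate)
Conditions: Cl3CC(=NH)OtBu (2 equiv), CH2Cl2/cyclohexane, rt
Reagents that add atoms: tert-butyl 2,2,2-trichloroacetimidate, CC(C)(C)OC(=N)C(Cl)(Cl)Cl
Why: Trichloroacetimidate esterification of a carboxylic acid runs under mildly acidic, amine-free conditions, so the maleate should not isomerise to the fumarate and the terminal alkyne is untouched.

Step 3
Reactants: 5 3,4-dihydroxybenzaldehyde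
Product: 6 3,4-bis[(4-methoxybenzyl)oxy]benzaldehyde
Conditions: PMBCl (2.2 equiv), K2CO3, KI (cat.), DMF, 60 °C, under argon
Reagents that add atoms: 4-methoxybenzyl chloride, COc1ccc(CCl)cc1
Why: Williamson etherification of both phenols under carbonate conditions gives ethers that withstand base, MnO2 and cationic rhodium yet fall to CF3CO2H together with the esters at the end.

Step 4
Reactants: 6 3,4-bis[(4-methoxybenzyl)oxy]benzaldehyde; 7 tert-butyl (triphenylphosphoranylidene)acetate
Product: 8 tert-butyl (E)-3-{3,4-bis[(4-methoxybenzyl)oxy]phenyl}prop-2-enoate (protected tert-butyl caffeate)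
Conditions: toluene, 80 °C
Reagents that add atoms: none
Why: Wittig olefination with a stabilised ylide should give the E-cinnamate under neutral conditions.

Step 5
Reactants: 4 tert-butyl propargyl maleate; 8 protected tert-butyl caffeate
Product: 9 di-tert-butyl (5R,6S,7R,7aR)-6-{3,4-bis[(4-methoxybenzyl)oxy]phenyl}-1-oxo-1,3,5,6,7,7a-hexahydro-2-benzofuran-5,7-dicarboxylate (lactone-fused cyclohexene; plan numbering C3 R, C4 S, C5 R, C6 R; C6 carboxyl tied to C7)
Conditions: [Rh(cod)2]BF4 (10 mol %), (R)-BINAP (10 mol %), H2 then argon (catalyst activation); 8 (3 equiv), slow addition of 4, (CH2Cl)2, 60 °C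
Reagents that add atoms: none
Why: Proposed new method: the cationic monovalent rhodium BINAP fragment should bind the alkyne and the maleate C=C of 4 and cyclise oxidatively to a trivalent rhodacyclopentene (C1–C6 formed) that has no exocyclic β-hydrogen at C5 and so cannot leak into Alder-ene cycloisomerisation; the carbonyl-bound caffeate 8 should then insert syn into the enolate-like Rh–C5 bond with C5 going to the aryl-bearing carbon C4, and reductive elimination of vinyl C2 with C3 should release 9. The closest known reaction types are the cationic rhodium bisphosphine [2+2+2] cycloaddition of 1,6-enynes with acrylamides and the rhodium BINAP cycloisomerisation of ester-tethered 1,6-enynes to γ-lactones; the propargyl enoate tether and a β-aryl acrylate as third partner are untested. The γ-lactone closes in the oxidative cyclisation as a five-membered ring with both rhodium–carbon bonds exocyclic to it, and the cyclohexene closes in the final C(sp2)–C(sp3) reductive elimination from a seven-membered rhodacycle. C5/C6 cis is copied from the Z-maleate and C3/C4 trans from the E-caffeate by the two syn additions, C4/C5 trans should follow from insertion with the aryl group anti to the C5 ester, and the enyne face, hence the absolute configuration, is chosen by (R)-BINAP. The step needs cross-coupling over enyne homo-coupling, one orientation of the caffeate and no maleate-to-fumarate isomerisation: the tether fixes the alkyne regiochemistry, the enolate character of Rh–C5 steers C5 to the β-carbon, excess 8 with slow addition of 4 favours the cross reaction, and the absence of free phosphine or amine keeps the maleate Z.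

Step 6
Reactants: 9 lactone-fused cyclohexene
Product: 11 2,4-di-tert-butyl 1-(4-methoxybenzyl) (1R,2R,3S,4R)-3-{3,4-bis[(4-methoxybenzyl)oxy]phenyl}-6-(hydroxymethyl)cyclohex-5-ene-1,2,4-tricarboxylate, via lithium hydroxy carboxylate 10 (not isolated)
Conditions: LiOH·H2O (1.05 equiv), THF/H2O, 0 °C; evaporate; PMBCl (1.2 equiv), Bu4NI (cat.), DMF, rt
Reagents that add atoms: lithium hydroxide, [Li+].[OH-]; 4-methoxybenzyl chloride, COc1ccc(CCl)cc1
Why: Hydroxide should open the unhindered γ-lactone much faster than it attacks the two tert-butyl esters (saponification), and SN2 alkylation of the carboxylate in the same flask means the hydroxy acid is never acidified and cannot close back, while C6 is protected from epimerisation once it is α to a carboxylate.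

Step 7
Reactants: 11 hydroxymethyl triester
Product: 12 2,4-di-tert-butyl 1-(4-methoxybenzyl) (1R,2R,3S,4R)-3-{3,4-bis[(4-methoxybenzyl)oxy]phenyl}-6-formylcyclohex-5-ene-1,2,4-tricarboxylate
Conditions: MnO2 (activated, excess), CH2Cl2, rt
Reagents that add atoms: none
Why: Manganese dioxide oxidises only the primary allylic alcohol to the conjugated aldehyde under neutral heterogeneous conditions (allylic alcohol oxidation), which also removes the hydroxyl that could re-lactonise.

Step 8
Reactants: 13 (R)-danshensu, (2R)-3-(3,4-dihydroxyphenyl)-2-hydroxypropanoic acid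
Product: 14 4-methoxybenzyl (2R)-3-{3,4-bis[(4-methoxybenzyl)oxy]phenyl}-2-hydroxypropanoate
Conditions: PMBCl (3.3 equiv), K2CO3, KI (cat.), DMF, rt, under argon
Reagents that add atoms: 4-methoxybenzyl chloride, COc1ccc(CCl)cc1
Why: Carbonate-mediated alkylation takes the carboxylate and both phenols but not the secondary alcohol (carboxylate alkylation and Williamson etherification), so the α-hydroxyl stays free and the R centre is untouched.

Step 9
Reactants: 14 protected danshensu; 15 (diethoxyphosphoryl)acetic acid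
Product: 16 4-methoxybenzyl (2R)-3-{3,4-bis[(4-methoxybenzyl)oxy]phenyl}-2-{[(diethoxyphosphoryl)acetyl]oxy}propanoate
Conditions: DCC, DMAP (cat.), CH2Cl2, 0 °C to rt
Reagents that add atoms: none
Why: Steglich esterification of the secondary alcohol with the phosphonoacetic acid breaks no bond at the stereocentre.

Step 10
Reactants: 12 formyl triester; 16 danshensu phosphonoacetate
Product: 17 2,4-di-tert-butyl 1-(4-methoxybenzyl) (1R,2R,3S,4R)-3-{3,4-bis[(4-methoxybenzyl)oxy]phenyl}-6-[(1E)-3-({(2R)-3-{3,4-bis[(4-methoxybenzyl)oxy]phenyl}-1-[(4-methoxybenzyl)oxy]-1-oxopropan-2-yl}oxy)-3-oxoprop-1-en-1-yl]cyclohex-5-ene-1,2,4-tricarboxylate (fully protected target)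
Conditions: LiCl, iPr2NEt, MeCN, 0 °C to rt
Reagents that add atoms: none
Why: Horner–Wadsworth–Emmons olefination with LiCl and an amine base should give the E-acrylate with a base too weak to epimerise C3, C6 or the danshensu centre.

Step 11
Reactants: 17 fully protected target
Product: 18 (1R,2R,3S,4R)-6-[(1E)-3-{[(1R)-1-carboxy-2-(3,4-dihydroxyphenyl)ethyl]oxy}-3-oxoprop-1-en-1-yl]-3-(3,4-dihydroxyphenyl)cyclohex-5-ene-1,2,4-tricarboxylic acid (CNP0327643.1)
Conditions: CF3CO2H/CH2Cl2 (1:1), anisole (40 equiv), 0 °C to rt; reverse-phase purification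
Reagents that add atoms: none
Why: Acidolysis by the SN1 path should cleave both tert-butyl esters, both 4-methoxybenzyl esters and all four 4-methoxybenzyl ethers at once, with anisole trapping the benzyl cations, while the dienoate, the secondary ester and all five stereocentres are stable to acid.

**Compound list**

1 | maleic anhydride | O=C1OC(=O)C=C1 | starting material
2 | propargyl alcohol (prop-2-yn-1-ol) | C#CCO | starting material
3 | (Z)-4-oxo-4-(prop-2-yn-1-yloxy)but-2-enoic acid | C#CCOC(=O)/C=C\C(=O)O | intermediate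
4 | tert-butyl prop-2-yn-1-yl (Z)-but-2-enedioate | C#CCOC(=O)/C=C\C(=O)OC(C)(C)C | intermediate
5 | 3,4-dihydroxybenzaldehyde | O=Cc1ccc(O)c(O)c1 | starting material
6 | 3,4-bis[(4-methoxybenzyl)oxy]benzaldehyde | O=Cc1ccc(OCc2ccc(OC)cc2)c(OCc2ccc(OC)cc2)c1 | intermediate
7 | tert-butyl (triphenylphosphoranylidene)acetate | CC(C)(C)OC(=O)C=P(c1ccccc1)(c1ccccc1)c1ccccc1 | starting material
8 | tert-butyl (E)-3-{3,4-bis[(4-methoxybenzyl)oxy]phenyl}prop-2-enoate | CC(C)(C)OC(=O)/C=C/c1ccc(OCc2ccc(OC)cc2)c(OCc2ccc(OC)cc2)c1 | intermediate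
9 | di-tert-butyl (5R,6S,7R,7aR)-6-{3,4-bis[(4-methoxybenzyl)oxy]phenyl}-1-oxo-1,3,5,6,7,7a-hexahydro-2-benzofuran-5,7-dicarboxylate | C1(COC2=O)=C[C@@H](C(=O)OC(C)(C)C)[C@H](c3ccc(OCc4ccc(OC)cc4)c(OCc4ccc(OC)cc4)c3)[C@@H](C(=O)OC(C)(C)C)[C@H]12 | intermediate
10 | 2,4-di-tert-butyl 1-lithium (1R,2R,3S,4R)-3-{3,4-bis[(4-methoxybenzyl)oxy]phenyl}-6-(hydroxymethyl)cyclohex-5-ene-1,2,4-tricarboxylate | OCC1=C[C@@H](C(=O)OC(C)(C)C)[C@H](c2ccc(OCc3ccc(OC)cc3)c(OCc3ccc(OC)cc3)c2)[C@@H](C(=O)OC(C)(C)C)[C@H]1C(=O)[O-].[Li+] | intermediate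
11 | 2,4-di-tert-butyl 1-(4-methoxybenzyl) (1R,2R,3S,4R)-3-{3,4-bis[(4-methoxybenzyl)oxy]phenyl}-6-(hydroxymethyl)cyclohex-5-ene-1,2,4-tricarboxylate | OCC1=C[C@@H](C(=O)OC(C)(C)C)[C@H](c2ccc(OCc3ccc(OC)cc3)c(OCc3ccc(OC)cc3)c2)[C@@H](C(=O)OC(C)(C)C)[C@H]1C(=O)OCc1ccc(OC)cc1 | intermediate
12 | 2,4-di-tert-butyl 1-(4-methoxybenzyl) (1R,2R,3S,4R)-3-{3,4-bis[(4-methoxybenzyl)oxy]phenyl}-6-formylcyclohex-5-ene-1,2,4-tricarboxylate | O=CC1=C[C@@H](C(=O)OC(C)(C)C)[C@H](c2ccc(OCc3ccc(OC)cc3)c(OCc3ccc(OC)cc3)c2)[C@@H](C(=O)OC(C)(C)C)[C@H]1C(=O)OCc1ccc(OC)cc1 | intermediate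
13 | (R)-danshensu, (2R)-3-(3,4-dihydroxyphenyl)-2-hydroxypropanoic acid | O[C@H](Cc1ccc(O)c(O)c1)C(=O)O | starting material
14 | 4-methoxybenzyl (2R)-3-{3,4-bis[(4-methoxybenzyl)oxy]phenyl}-2-hydroxypropanoate | O[C@H](Cc1ccc(OCc2ccc(OC)cc2)c(OCc2ccc(OC)cc2)c1)C(=O)OCc1ccc(OC)cc1 | intermediate
15 | (diethoxyphosphoryl)acetic acid | CCOP(=O)(CC(=O)O)OCC | starting material
16 | 4-methoxybenzyl (2R)-3-{3,4-bis[(4-methoxybenzyl)oxy]phenyl}-2-{[(diethoxyphosphoryl)acetyl]oxy}propanoate | CCOP(=O)(CC(=O)O[C@H](Cc1ccc(OCc2ccc(OC)cc2)c(OCc2ccc(OC)cc2)c1)C(=O)OCc1ccc(OC)cc1)OCC | intermediate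
17 | 2,4-di-tert-butyl 1-(4-methoxybenzyl) (1R,2R,3S,4R)-3-{3,4-bis[(4-methoxybenzyl)oxy]phenyl}-6-[(1E)-3-({(2R)-3-{3,4-bis[(4-methoxybenzyl)oxy]phenyl}-1-[(4-methoxybenzyl)oxy]-1-oxopropan-2-yl}oxy)-3-oxoprop-1-en-1-yl]cyclohex-5-ene-1,2,4-tricarboxylate | O=C(/C=C/C1=C[C@@H](C(=O)OC(C)(C)C)[C@H](c2ccc(OCc3ccc(OC)cc3)c(OCc3ccc(OC)cc3)c2)[C@@H](C(=O)OC(C)(C)C)[C@H]1C(=O)OCc1ccc(OC)cc1)O[C@H](Cc1ccc(OCc2ccc(OC)cc2)c(OCc2ccc(OC)cc2)c1)C(=O)OCc1ccc(OC)cc1 | intermediate
18 | (1R,2R,3S,4R)-6-[(1E)-3-{[(1R)-1-carboxy-2-(3,4-dihydroxyphenyl)ethyl]oxy}-3-oxoprop-1-en-1-yl]-3-(3,4-dihydroxyphenyl)cyclohex-5-ene-1,2,4-tricarboxylic acid (CNP0327643.1) | O=C(/C=C/C1=C[C@@H](C(=O)O)[C@H](c2ccc(O)c(O)c2)[C@@H](C(=O)O)[C@H]1C(=O)O)O[C@H](Cc1ccc(O)c(O)c1)C(=O)O | target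

**Step count and risks**

Total: 11 steps. Longest linear sequence: 7 steps (1, 2, 5, 6, 7, 10, 11; the branch 3, 4, 5, 6, 7, 10, 11 is equally long).

Steps most likely to fail:

1. Step 5. The caffeate may fail to insert into the rhodacyclopentene, so that the enyne is consumed by homo-coupling, or it may insert with the opposite orientation or with poor facial selectivity. The fallback sets out from 8 and comes back at 9, and closes the cyclohexene by a Diels–Alder reaction instead. Heck coupling of commercial 4-bromofuran-2(5H)-one with tert-butyl acrylate (Pd(OAc)2, Bu4NCl, NaHCO3, DMF, 60 °C) should give the dienyl butenolide tert-butyl (E)-3-(5-oxo-2,5-dihydrofuran-3-yl)prop-2-enoate F1, whose diene C6=C1–C2=C3 already holds the lactone and the C3 ester. Heating F1 with 8 (toluene, 170 °C, sealed tube, BHT, or 12 kbar at rt) in an ester-endo [4+2] cycloaddition should form C3–C4 and C5–C6 and give 9 as the racemate with the same 3,4-trans, 4,5-trans, 5,6-cis pattern. The enantiomers would be parted on a chiral stationary phase, or as diastereomers after the coupling with 16.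

2. Step 6. The hydroxy ester may close back to the lactone with loss of 4-methoxybenzyl alcohol before or during the oxidation, and prolonged exposure to base may epimerise C6 or move the C1=C2 double bond into conjugation with the lactone. The fallback sets out from 10 and comes back at 18, and makes no ester at C6 at all. The salt 10 is oxidised as such with MnO2 (THF, rt) and the mixture is acidified with cold dilute HCl to give 2,4-di-tert-butyl 1-hydrogen (1R,2R,3S,4R)-3-{3,4-bis[(4-methoxybenzyl)oxy]phenyl}-6-formylcyclohex-5-ene-1,2,4-tricarboxylate F2, an aldehyde acid that may rest as its cyclic hydroxy-lactone tautomer but keeps C7 at the aldehyde level. Horner–Wadsworth–Emmons reaction of F2 with 16 (LiCl, iPr2NEt 3 equiv, MeCN) on the open form should give the corresponding 1-hydrogen ester of 17, 2,4-di-tert-butyl 1-hydrogen (1R,2R,3S,4R)-3-{3,4-bis[(4-methoxybenzyl)oxy]phenyl}-6-[(1E)-3-({(2R)-3-{3,4-bis[(4-methoxybenzyl)oxy]phenyl}-1-[(4-methoxybenzyl)oxy]-1-oxopropan-2-yl}oxy)-3-oxoprop-1-en-1-yl]cyclohex-5-ene-1,2,4-tricarboxylate F3. The CF3CO2H/anisole treatment of step 11 then gives 18.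

3. Step 10. The amine base may remove the C3 proton, which is α to an ester and vinylogous to the aldehyde, leading to epimerisation at C3 or drift of the double bond out of conjugation. The fallback sets out from 14 and comes back at 17, and uses a preformed neutral ylide so that no base meets the aldehyde. Acylation of 14 with bromoacetyl bromide (pyridine, CH2Cl2, 0 °C) should give 4-methoxybenzyl (2R)-3-{3,4-bis[(4-methoxybenzyl)oxy]phenyl}-2-[(bromoacetyl)oxy]propanoate F4. With PPh3 (toluene, rt) this gives the phosphonium salt (2-{[(2R)-3-{3,4-bis[(4-methoxybenzyl)oxy]phenyl}-1-[(4-methoxybenzyl)oxy]-1-oxopropan-2-yl]oxy}-2-oxoethyl)triphenylphosphonium bromide F5. Washing with cold aqueous Na2CO3 gives the stabilised ylide 4-methoxybenzyl (2R)-3-{3,4-bis[(4-methoxybenzyl)oxy]phenyl}-2-{[(triphenyl-λ5-phosphanylidene)acetyl]oxy}propanoate F6. Wittig reaction of F6 with 12 in toluene at 40 °C should give 17 with the same E geometry.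

**Further compounds**

F1 | step 5 | tert-butyl (E)-3-(5-oxo-2,5-dihydrofuran-3-yl)prop-2-enoate | O=C1OCC(/C=C/C(=O)OC(C)(C)C)=C1
F2 | step 6 | 2,4-di-tert-butyl 1-hydrogen (1R,2R,3S,4R)-3-{3,4-bis[(4-methoxybenzyl)oxy]phenyl}-6-formylcyclohex-5-ene-1,2,4-tricarboxylate | O=CC1=C[C@@H](C(=O)OC(C)(C)C)[C@H](c2ccc(OCc3ccc(OC)cc3)c(OCc3ccc(OC)cc3)c2)[C@@H](C(=O)OC(C)(C)C)[C@H]1C(=O)O
F3 | step 6 | 2,4-di-tert-butyl 1-hydrogen (1R,2R,3S,4R)-3-{3,4-bis[(4-methoxybenzyl)oxy]phenyl}-6-[(1E)-3-({(2R)-3-{3,4-bis[(4-methoxybenzyl)oxy]phenyl}-1-[(4-methoxybenzyl)oxy]-1-oxopropan-2-yl}oxy)-3-oxoprop-1-en-1-yl]cyclohex-5-ene-1,2,4-tricarboxylate | O=C(/C=C/C1=C[C@@H](C(=O)OC(C)(C)C)[C@H](c2ccc(OCc3ccc(OC)cc3)c(OCc3ccc(OC)cc3)c2)[C@@H](C(=O)OC(C)(C)C)[C@H]1C(=O)O)O[C@H](Cc1ccc(OCc2ccc(OC)cc2)c(OCc2ccc(OC)cc2)c1)C(=O)OCc1ccc(OC)cc1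
F4 | step 10 | 4-methoxybenzyl (2R)-3-{3,4-bis[(4-methoxybenzyl)oxy]phenyl}-2-[(bromoacetyl)oxy]propanoate | BrCC(=O)O[C@H](Cc1ccc(OCc2ccc(OC)cc2)c(OCc2ccc(OC)cc2)c1)C(=O)OCc1ccc(OC)cc1
F5 | step 10 | (2-{[(2R)-3-{3,4-bis[(4-methoxybenzyl)oxy]phenyl}-1-[(4-methoxybenzyl)oxy]-1-oxopropan-2-yl]oxy}-2-oxoethyl)triphenylphosphonium bromide | [Br-].O=C(C[P+](c1ccccc1)(c1ccccc1)c1ccccc1)O[C@H](Cc1ccc(OCc2ccc(OC)cc2)c(OCc2ccc(OC)cc2)c1)C(=O)OCc1ccc(OC)cc1
F6 | step 10 | 4-methoxybenzyl (2R)-3-{3,4-bis[(4-methoxybenzyl)oxy]phenyl}-2-{[(triphenyl-λ5-phosphanylidene)acetyl]oxy}propanoate | O=C(C=P(c1ccccc1)(c1ccccc1)c1ccccc1)O[C@H](Cc1ccc(OCc2ccc(OC)cc2)c(OCc2ccc(OC)cc2)c1)C(=O)OCc1ccc(OC)cc1
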